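The readings were computed with made-up constants, and the scatter is random.

Equal molar product from alder and oak looks like saturation, but percentages of the charge can agree just as well, and the shape of the curve has to choose between the two readings.

| flask | starting material | free enzyme | temperature | remark | time |
|---|---|---|---|---|---|
| alder | 0.15 M (fed, over 2.5 h) | 6.6 µM | 37 °C | run made earlier; the fed solution adds 0.50 times the starting volume |  |
| oak | 0.20 M (fed, over 2.5 h) | 6.6 µM | 37 °C | run made earlier; the fed solution adds 0.50 times the starting volume |  |
| red | 0.10 M (fed, over 2.5 h) | 6.6 µM | 37 °C | the fed solution adds 0.50 times the starting volume | 2.5 h |
| amber | 0.10 M | 12 µM | 22 °C | everything together at the start, the whole solution of starting material included, so that from the start the volume is larger by 0.50 times the starting volume | 2.5 h |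

Red is fed throughout, so its end depends on how quickly fed starting material turns over. Amber gets everything at once, so its starting material falls from the start; it has more enzyme in a colder bath.

- alder (time / min: product / %): 2.50: 1.2; 4.00: 0; 6.00: 0.5; 10.0: 1.9; 20.0: 6.6; 30.0: 11.8
- oak (time / min: product / %): 5.00: 0; 10.0: 2.6; 15.0: 4.3; 20.0: 5.5; 25.0: 8.4; 30.0: 9.0

(readings scatter by 1 percentage point)

- amounts are per litre of the starting volume; all of the dose is in the solution fed
- the earlier runs do not show what temperature does; that part of a forecast is a guess
- percentages count the whole charge, also what has not yet gone in
- no earlier run changes the charge of free enzyme; that part of a forecast is a guess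

* which of the two ends with the higher amount of product, in percent of the starting material charged ("neither" if they lie within 2 percentage points) (red / amber / neither)
* product at the end, in percent of the starting material charged, red
* product at the end, in percent of the starting material charged, amber

Alder gains 1.9% of its charge in its first 10.0 min but 5.2 percentage points in the last 10.0 min of its readings, so its rate reads as climbing while starting material gathers, which looks pseudo-first-order. Over those last 10.0 min, averaged across alder and oak, product rises by 0.00435 min⁻¹ of the charge. At mid-span 16.7% has been fed and 8.22% is product, so 8.44% is held.

The waiting time, held share over conversion rate, 19.4 min, is a reading with wide scatter. With a steady feed and a steady waiting time, the held share at the end of the feed is the waiting time over the dosing time, multiplied by the fraction of a decay with that waiting time completed during dosing.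

My reckoning leaves out thinning by the added volume, in red and in amber alike. For red it gives a held share of 12.9% at the end, so 87.1% product. For amber the waiting time is guessed to scale inversely with enzyme and to grow by a factor 3 in the cold, which gives 32.0 min. The reckoning then leaves 0.924% in amber, so it puts amber higher.

The forecast differs: “The enzyme is therefore near saturation”. It gives 78% for red (62% to 90%) and 68% for amber (40% to 92%), and names red.

Red ends at 84.7% and amber at 99.7%, so amber ends higher.

    free enzyme → unfolded enzyme (k = 0.0226 h⁻¹, Ea = 206 kJ mol⁻¹)
    starting material + free enzyme → product + free enzyme, rate k2*[starting material]*[free enzyme]/(1 + ([starting material]/Km2)) (0.0856 M, k = 6.60 × 10⁵ M⁻¹ h⁻¹, Ea = 36.0 kJ mol⁻¹)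
    (constants at 37 °C)

At its end red still holds 15.3% as starting material, against the 12.9% reckoned from the waiting time, with 94.5% of its catalyst as free enzyme. With 1.6 × 10⁻⁶ M of free enzyme in the otherwise unchanged red flask, the waiting time, reckoned inversely with free enzyme, comes to 80.1 min. The same rule then gives a held share of 45.2% at the end, and that flask holds 53.8% as starting material.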